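**A direct plan and its weak points**

A direct plan would make the aroyl(methoxy)acetate A1 by a crossed Claisen condensation, turn it into the enol triflate A2, join this to the ring A phenol A3 by vinylic substitution and saponify to the β-aryloxyacrylic acid A4.
Friedel–Crafts acylation of A4 (bond C4–C4a) would close ring C last, giving the 5,7-diallyl ether A5, and palladium-catalysed deallylation would end the route.
Weak point 1, the passage from 2,4,6-trihydroxybenzaldehyde A6 to A3 (bis-allylation, MOM ether, Dakin oxidation, methylation, MOM removal): five operations would only move protecting groups and oxidation levels around a ring that is bought.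
Weak point 2, the substitution of the tetrasubstituted enol triflate A2 by the phenoxide: attack at sulfur would compete with attack at carbon, and the E geometry that the ring closure needs would not be under control.
Weak point 3, the acylium ring closure followed by the final deallylation: both would expose the prenyl ether, late in the route, to an acid chloride medium and to an allyl-cleaving palladium catalyst.

**Retrosynthetic overview of the new route**

Ring C is bought, not made: kojic acid already holds O1, C2, C3–O, C4=O, C4a and C8a, and its CH2–O group is C8 with the oxygen of the future 8-methoxyl.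
Ring B is attached at C2 by Suzuki coupling after bromination, and the two hydroxyls are methylated once, as the 3- and 8-methoxyls.
Ring A is built last from open-chain atoms: C7 comes from CO2, C6 and C5 from Meldrum's acid, and one thermal step lets an α-oxoketene acylate C4a (bond C4a–C5) and aromatise to the 5,7-dihydroxy-8-methoxy ring.
Because O1–C8a and the C8 methoxyl exist from the start, the 8- versus 6-methoxy question cannot arise; no ring A phenol is ever protected, no enol triflate geometry matters, and nothing is deprotected at the end.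

Key step: step 7

Remark: kojic acid is assumed to brominate at C6 (ortho to the enolic hydroxyl), the site of its other electrophilic substitutions, and the phenol boronate 4 is taken as an article of commerce.

**Route**

Step 1
Reactants: 1 kojic acid (5-hydroxy-2-(hydroxymethyl)-4H-pyran-4-one)
Product: 2 2-bromo-3-hydroxy-6-(hydroxymethyl)-4H-pyran-4-one (6-bromokojic acid)
Conditions: NBS (1.05 equiv), MeCN/H2O, 0 °C to rt
Reagents that add atoms: N-bromosuccinimide, O=C1CCC(=O)N1Br
Why: Electrophilic bromination of the enolic 3-hydroxy-4-pyranone at the carbon ortho to the hydroxyl and next to the ring oxygen, where kojic acid also takes up Mannich and hydroxymethyl electrophiles; this carbon becomes C2 of the flavone.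

Step 2
Reactants: 2 2-bromo-3-hydroxy-6-(hydroxymethyl)-4H-pyran-4-one
Product: 3 2-bromo-3-methoxy-6-(methoxymethyl)-4H-pyran-4-one
Conditions: MeI (excess), Ag2O (3 equiv), MeCN, 40 °C, dark
Reagents that add atoms: iodomethane, CI
Why: Purdie methylation of the enolic and the primary hydroxyl in one operation, in which silver oxide takes up HI without forming a free alkoxide that could displace the vinylogous acyl bromide; the two methyl groups are the 3- and 8-methoxyls of the target.

Step 3
Reactants: 4 2-methoxy-4-(4,4,5,5-tetramethyl-1,3,2-dioxaborolan-2-yl)phenol; 5 prenyl bromide (1-bromo-3-methylbut-2-ene)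
Product: 6 2-{3-methoxy-4-[(3-methylbut-2-en-1-yl)oxy]phenyl}-4,4,5,5-tetramethyl-1,3,2-dioxaborolane
Conditions: K2CO3, DMF, rt
Reagents that add atoms: none
Why: Williamson ether synthesis (SN2 of the phenoxide on the primary allylic bromide), in which anhydrous carbonate leaves the pinacol boronate untouched.

Step 4
Reactants: 3 2-bromo-3-methoxy-6-(methoxymethyl)-4H-pyran-4-one; 6 aryl pinacol boronate
Product: 7 3-methoxy-6-(methoxymethyl)-2-{3-methoxy-4-[(3-methylbut-2-en-1-yl)oxy]phenyl}-4H-pyran-4-one
Conditions: PdCl2(dppf) (3 mol%), K3PO4 (2 equiv), 1,4-dioxane/H2O (10:1), 70 °C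
Reagents that add atoms: none
Why: Suzuki–Miyaura coupling, in which zerovalent palladium should insert into the C–Br bond of the vinylogous acyl bromide much faster than it ionises the prenyl aryl ether, and the mild phosphate base should spare the pyranone ring.

Step 5
Reactants: 7 2-aryl-3-methoxy-6-(methoxymethyl)-4H-pyran-4-one
Product: 8 2-methoxy-2-(5-methoxy-6-{3-methoxy-4-[(3-methylbut-2-en-1-yl)oxy]phenyl}-4-oxo-4H-pyran-2-yl)acetic acid (racemic)
Conditions: LiN(iPr)2 (1.1 equiv), THF, −78 °C; CO2 (dry gas), −78 to −30 °C; then 1 M HCl, 0 °C, to pH 3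
Reagents that add atoms: carbon dioxide, O=C=O
Why: Lateral (vinylogous) deprotonation of the CH2 group at C6 of the 4-pyranone gives an extended enolate that is carboxylated at the exocyclic carbon, since attack at the ring carbon would break the pyranone conjugation; the new stereocentre forms as a racemate and is erased when ring A aromatises in step 7.

Step 6
Reactants: 8 pyranylmethoxyacetic acid; 9 Meldrum's acid (2,2-dimethyl-1,3-dioxane-4,6-dione)
Product: 10 5-[1-hydroxy-2-methoxy-2-(5-methoxy-6-{3-methoxy-4-[(3-methylbut-2-en-1-yl)oxy]phenyl}-4-oxo-4H-pyran-2-yl)ethylidene]-2,2-dimethyl-1,3-dioxane-4,6-dione (racemic, enol form)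
Conditions: DCC (1.1 equiv), DMAP (1.2 equiv), CH2Cl2, −10 °C to rt; filtration; wash with cold aq. KHSO4; used crude
Reagents that add atoms: none
Why: C-Acylation of Meldrum's acid (Oikawa–Yonemitsu reaction), in which the carbodiimide-activated acid is taken up by the non-basic Meldrum's acid anion, so that the acidic hydrogen next to the carboxyl is tolerated.

Step 7
Reactants: 10 acyl Meldrum's acid
Product: 12 5,7-dihydroxy-3,8-dimethoxy-2-{3-methoxy-4-[(3-methylbut-2-en-1-yl)oxy]phenyl}-4H-chromen-4-one (the target), via acylketene 11 (not isolated)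
Conditions: toluene (0.005 M), slow addition into refluxing solvent (110 °C), N2 stream, 2–4 h
Reagents that add atoms: none
Why: Proposed new method: on heating, 10 should lose acetone and CO2 by the usual cycloreversion of acyl Meldrum's acids to the α-oxoketene 11, whose enol (C8=C7–OH, conjugated with the pyranone) is a dienylketene C4a=C8a–C8=C7–C6=C5=O; a 6π electrocyclisation, equivalent to attack of the nucleophilic enol-ether β-carbon C4a on the ketene carbon C5, forms the C4a–C5 bond, and two proton shifts aromatise the new ring to the 5,7-dihydroxy-8-methoxy pattern. The closest known reaction types are the dienylketene electrocyclisation that ends the Danheiser benzannulation, the trapping of α-oxoketenes from acyl Meldrum's acids and dioxinones by tethered nucleophiles, and the acid-mediated closure of 4-aryl-3-oxobutanoates to naphthalene-1,3-diols; what is new is a neutral, thermal C-acylation of a 4-pyranone C–H by such a ketene. Ring A closes as a six-membered carbocycle from C4a, C8a, C8, C7, C6 and C5, with the ketene C=C inside the ring and the ketene C=O outside it, where it becomes the chelated 5-hydroxyl. No stereocentre is formed, and the racemic centre at C8 disappears. The step needs C- over O-acylation and intra- over intermolecular reaction: C4a is the only nucleophile within six-membered reach of C5 (the pyranone carbonyl oxygen would have to close an eight-membered ring), and high dilution with slow addition holds back ketene dimerisation; the regiochemistry cannot vary because O1–C8a and the C8 methoxyl are already in place, and the neutral medium at 110 °C should spare the prenyl ether, whose Claisen rearrangement needs higher temperatures.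

**Compound list**

1 | kojic acid (5-hydroxy-2-(hydroxymethyl)-4H-pyran-4-one) | OCc1cc(=O)c(O)co1 | starting material
2 | 2-bromo-3-hydroxy-6-(hydroxymethyl)-4H-pyran-4-one | OCc1cc(=O)c(O)c(Br)o1 | intermediate
3 | 2-bromo-3-methoxy-6-(methoxymethyl)-4H-pyran-4-one | COCc1cc(=O)c(OC)c(Br)o1 | intermediate
4 | 2-methoxy-4-(4,4,5,5-tetramethyl-1,3,2-dioxaborolan-2-yl)phenol | COc1cc(B2OC(C)(C)C(C)(C)O2)ccc1O | starting material
5 | prenyl bromide (1-bromo-3-methylbut-2-ene) | CC(C)=CCBr | starting material
6 | 2-{3-methoxy-4-[(3-methylbut-2-en-1-yl)oxy]phenyl}-4,4,5,5-tetramethyl-1,3,2-dioxaborolane | COc1cc(B2OC(C)(C)C(C)(C)O2)ccc1OCC=C(C)C | intermediate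
7 | 3-methoxy-6-(methoxymethyl)-2-{3-methoxy-4-[(3-methylbut-2-en-1-yl)oxy]phenyl}-4H-pyran-4-one | COCc1cc(=O)c(OC)c(-c2ccc(OCC=C(C)C)c(OC)c2)o1 | intermediate
8 | 2-methoxy-2-(5-methoxy-6-{3-methoxy-4-[(3-methylbut-2-en-1-yl)oxy]phenyl}-4-oxo-4H-pyran-2-yl)acetic acid (racemic) | COC(C(=O)O)c1cc(=O)c(OC)c(-c2ccc(OCC=C(C)C)c(OC)c2)o1 | intermediate
9 | Meldrum's acid (2,2-dimethyl-1,3-dioxane-4,6-dione) | CC1(C)OC(=O)CC(=O)O1 | starting material
10 | 5-[1-hydroxy-2-methoxy-2-(5-methoxy-6-{3-methoxy-4-[(3-methylbut-2-en-1-yl)oxy]phenyl}-4-oxo-4H-pyran-2-yl)ethylidene]-2,2-dimethyl-1,3-dioxane-4,6-dione (racemic, enol form) | COC(C(O)=C1C(=O)OC(C)(C)OC1=O)c1cc(=O)c(OC)c(-c2ccc(OCC=C(C)C)c(OC)c2)o1 | intermediate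
11 | 4-methoxy-4-(5-methoxy-6-{3-methoxy-4-[(3-methylbut-2-en-1-yl)oxy]phenyl}-4-oxo-4H-pyran-2-yl)buta-1-ene-1,3-dione (racemic; formed in the flask, not isolated) | COC(C(=O)C=C=O)c1cc(=O)c(OC)c(-c2ccc(OCC=C(C)C)c(OC)c2)o1 | intermediate
12 | 5,7-dihydroxy-3,8-dimethoxy-2-{3-methoxy-4-[(3-methylbut-2-en-1-yl)oxy]phenyl}-4H-chromen-4-one | COc1cc(-c2oc3c(OC)c(O)cc(O)c3c(=O)c2OC)ccc1OCC=C(C)C | target

**Step count and risks**

Total step count: 7. Longest linear sequence: 6 steps (steps 1, 2, 4, 5, 6, 7, from kojic acid).

Steps most likely to fail: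

1. Step 7 (proposed new method). The α-oxoketene may be used up by dimerisation or by intermolecular O-acylation faster than the weakly nucleophilic C4a attacks it. The fallback uses known reaction types only, sets out from 3 and comes back at 12. It places the C5 carbon on C4a before ring B is attached, so that ring A closes by an anionic Claisen condensation of the toluate-anion type instead of a ketene acylation. Bromination of 3 at its only ring C–H (Br2, NaOAc, AcOH) would give 2,5-dibromo-3-methoxy-6-(methoxymethyl)-4H-pyran-4-one F1. Suzuki coupling with 6 at the more reactive C–Br bond on the oxygen-bearing carbon would give 3-bromo-5-methoxy-2-(methoxymethyl)-6-{3-methoxy-4-[(3-methylbut-2-en-1-yl)oxy]phenyl}-4H-pyran-4-one F2. Methoxycarbonylation (Pd(OAc)2, 1,1'-bis(diphenylphosphino)ferrocene, CO, MeOH, Et3N) would give methyl 5-methoxy-2-(methoxymethyl)-6-{3-methoxy-4-[(3-methylbut-2-en-1-yl)oxy]phenyl}-4-oxo-4H-pyran-3-carboxylate F3. Lateral deprotonation (LiN(iPr)2, THF, −78 °C) and acylation with N-methoxy-N-methylacetamide would give methyl 5-methoxy-2-(1-methoxy-2-oxopropyl)-6-{3-methoxy-4-[(3-methylbut-2-en-1-yl)oxy]phenyl}-4-oxo-4H-pyran-3-carboxylate F4. Its methyl ketone enolate (NaH, THF) would close onto the neighbouring ester and give 12 after loss of methanol and enolisation.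

2. Step 6. Activation of the acid, whose hydrogen next to the carboxyl is very acidic, may lead to ketene dimers or to loss of CO2 instead of C-acylation of Meldrum's acid. The fallback sets out from 8 and comes back at 11. A Masamune–Brooks homologation (1,1'-carbonyldiimidazole, THF; then Mg(O2CCH2CO2tBu)2) would give the isolable β-keto ester tert-butyl 4-methoxy-4-(5-methoxy-6-{3-methoxy-4-[(3-methylbut-2-en-1-yl)oxy]phenyl}-4-oxo-4H-pyran-2-yl)-3-oxobutanoate F5. Heating F5 in toluene/xylene with distillation of tert-butanol is the established way from tert-butyl β-keto esters to α-oxoketenes and would give 11.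

3. Step 2. Etherification of the primary hydroxyl may stay incomplete, or the vinylogous acyl bromide may be displaced during the double methylation. The fallback sets out from 1 and comes back at 3. It brings in the side-chain methoxyl by substitution at carbon before the ring is brominated. SOCl2 would give 2-(chloromethyl)-5-hydroxy-4H-pyran-4-one F6. NaOMe in MeOH would give 5-hydroxy-2-(methoxymethyl)-4H-pyran-4-one F7. NBS would give 2-bromo-3-hydroxy-6-(methoxymethyl)-4H-pyran-4-one F8. MeI and K2CO3 in acetone would then methylate only the enolic hydroxyl and give 3.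

**Further compounds**

F1 | step 7 | 2,5-dibromo-3-methoxy-6-(methoxymethyl)-4H-pyran-4-one | COCc1oc(Br)c(OC)c(=O)c1Br
F2 | step 7 | 3-bromo-5-methoxy-2-(methoxymethyl)-6-{3-methoxy-4-[(3-methylbut-2-en-1-yl)oxy]phenyl}-4H-pyran-4-one | COCc1oc(-c2ccc(OCC=C(C)C)c(OC)c2)c(OC)c(=O)c1Br
F3 | step 7 | methyl 5-methoxy-2-(methoxymethyl)-6-{3-methoxy-4-[(3-methylbut-2-en-1-yl)oxy]phenyl}-4-oxo-4H-pyran-3-carboxylate | COCc1oc(-c2ccc(OCC=C(C)C)c(OC)c2)c(OC)c(=O)c1C(=O)OC
F4 | step 7 | methyl 5-methoxy-2-(1-methoxy-2-oxopropyl)-6-{3-methoxy-4-[(3-methylbut-2-en-1-yl)oxy]phenyl}-4-oxo-4H-pyran-3-carboxylate (racemic) | COC(C(C)=O)c1oc(-c2ccc(OCC=C(C)C)c(OC)c2)c(OC)c(=O)c1C(=O)OC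
F5 | step 6 | tert-butyl 4-methoxy-4-(5-methoxy-6-{3-methoxy-4-[(3-methylbut-2-en-1-yl)oxy]phenyl}-4-oxo-4H-pyran-2-yl)-3-oxobutanoate (racemic) | COC(C(=O)CC(=O)OC(C)(C)C)c1cc(=O)c(OC)c(-c2ccc(OCC=C(C)C)c(OC)c2)o1
F6 | step 2 | 2-(chloromethyl)-5-hydroxy-4H-pyran-4-one | ClCc1cc(=O)c(O)co1
F7 | step 2 | 5-hydroxy-2-(methoxymethyl)-4H-pyran-4-one | COCc1cc(=O)c(O)co1
F8 | step 2 | 2-bromo-3-hydroxy-6-(methoxymethyl)-4H-pyran-4-one | COCc1cc(=O)c(O)c(Br)o1
A1 | direct plan | methyl 2-methoxy-3-{3-methoxy-4-[(3-methylbut-2-en-1-yl)oxy]phenyl}-3-oxopropanoate (racemic) | COC(C(=O)OC)C(=O)c1ccc(OCC=C(C)C)c(OC)c1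
A2 | direct plan | methyl (E)-2-methoxy-3-{3-methoxy-4-[(3-methylbut-2-en-1-yl)oxy]phenyl}-3-[(trifluoromethylsulfonyl)oxy]prop-2-enoate | CO/C(C(=O)OC)=C(/OS(=O)(=O)C(F)(F)F)c1ccc(OCC=C(C)C)c(OC)c1
A3 | direct plan | 3,5-bis(allyloxy)-2-methoxyphenol | COc1c(O)cc(OCC=C)cc1OCC=C
A4 | direct plan | (E)-3-[3,5-bis(allyloxy)-2-methoxyphenoxy]-2-methoxy-3-{3-methoxy-4-[(3-methylbut-2-en-1-yl)oxy]phenyl}prop-2-enoic acid | CO/C(C(=O)O)=C(/Oc1cc(OCC=C)cc(OCC=C)c1OC)c1ccc(OCC=C(C)C)c(OC)c1
A5 | direct plan | 5,7-bis(allyloxy)-3,8-dimethoxy-2-{3-methoxy-4-[(3-methylbut-2-en-1-yl)oxy]phenyl}-4H-chromen-4-one | COc1cc(-c2oc3c(OC)c(OCC=C)cc(OCC=C)c3c(=O)c2OC)ccc1OCC=C(C)C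
A6 | direct plan | 2,4,6-trihydroxybenzaldehyde | O=Cc1c(O)cc(O)cc1O
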